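**Retrosynthetic overview**

1. The last skeletal bond is the interflavan bond C4 (robinetinidol unit) to C8 (gallocatechin unit), made by Friedel–Crafts alkylation of ring A of a benzylated gallocatechin with the C4 cation of a benzylated robinetinidol-4-ol; global hydrogenolysis ends the route.
2. Each ring C is cut at O1–C8a and at C2–C3, which excises the C2(aryl)=O1 unit as 3,4,5-tris(benzyloxy)benzaldehyde and leaves ring A carrying C4–C3 as an aryl ketone with fluorine on C8a.
3. Enabling feature: in ring C, O1 and C3 are both bonded to C2, while their other anchors C8a and C4a are ortho neighbours on ring A. A temporary C4 ketone makes C3 an enol carbon and opens C8a (ortho to the acyl-bearing C4a) to SNAr, so one aldehyde C=O is stitched across C3 and C8a in a single asymmetric Mukaiyama aldol/SNAr annulation that sets C2 and C3.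
4. The C4 ketone is afterwards removed (gallocatechin unit) or reduced to the ionisable C4 alcohol (robinetinidol unit).
5. Ring order: rings A and B are bought as arenes; ring C of the gallocatechin unit (steps 1–5), ring C of the robinetinidol unit (steps 6–9), interflavan bond (step 10), deprotection (step 11).

Key step: step 4

Assumption: the label 4alpha is read as the 3,4-trans arrangement that the SMILES encodes, which is 2R,3S,4S in the robinetinidol unit and 2R,3S in the gallocatechin unit.

**Route**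

Step 1
Reactants: 1 1,3,5-trifluorobenzene
Product: 2 1,3-bis(benzyloxy)-5-fluorobenzene
Conditions: BnOH (2.1 equiv), NaH (2.2 equiv), NMP, 0 to 100 °C
Reagents that add atoms: benzyl alcohol, OCc1ccccc1
Why: Nucleophilic aromatic substitution by benzyloxide should displace two of the three mutually meta fluorines in turn, and the third is spared at controlled stoichiometry because each alkoxy group installed replaces an activating fluorine.

Step 2
Reactants: 2 1,3-bis(benzyloxy)-5-fluorobenzene; 3 2-(benzyloxy)-N-methoxy-N-methylacetamide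
Product: 5 2-(benzyloxy)-1-[2,4-bis(benzyloxy)-6-fluorophenyl]ethan-1-one, via aryllithium 4 (not isolated)
Conditions: n-BuLi, THF, −78 °C; then 3, −78 to −40 °C; H2O
Reagents that add atoms: none
Why: Directed ortho-metalation should occur at the most acidic ring C–H, the one flanked by fluorine and a benzyloxy group, and the aryllithium, kept cold to avoid loss of LiF, is acylated once by the Weinreb amide (Weinreb ketone synthesis), which places the future C4 carbonyl ortho to the fluorine that becomes the leaving group at C8a.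

Step 3
Reactants: 5 2-(benzyloxy)-1-[2,4-bis(benzyloxy)-6-fluorophenyl]ethan-1-one
Product: 7 {[(Z)-2-(benzyloxy)-1-[2,4-bis(benzyloxy)-6-fluorophenyl]ethenyl]oxy}trimethylsilane, via lithium enolate 6 (not isolated)
Conditions: LiN(SiMe3)2, THF, −78 °C; Me3SiCl, −78 °C to rt
Reagents that add atoms: chlorotrimethylsilane, C[Si](C)(C)Cl
Why: Kinetic deprotonation gives the lithium enolate in which the enolate oxygen and the benzyloxy oxygen chelate lithium, and O-silylation fixes this geometry as the (Z)-enol silane (silyl enol ether formation).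

Step 4
Reactants: 7 {[(Z)-2-(benzyloxy)-1-[2,4-bis(benzyloxy)-6-fluorophenyl]ethenyl]oxy}trimethylsilane; 8 3,4,5-tris(benzyloxy)benzaldehyde
Product: 10 (2R,3R)-3,5,7-tris(benzyloxy)-2-[3,4,5-tris(benzyloxy)phenyl]chroman-4-one, via anti-aldol silyl ether 9 (not isolated)
Conditions: Sn(OTf)2 (20 mol%), (S)-1-ethyl-2-(piperidin-1-ylmethyl)pyrrolidine (24 mol%), EtCN, −78 °C, slow addition of 7 and 8; then Bu4N[Ph3SiF2] (0.5 equiv), THF, −78 to −20 °C; AcOH
Reagents that add atoms: none
Why: Proposed new method: the divalent tin–diamine Lewis acid activates aldehyde 8 and the enol carbon C3 of 7 adds to C2 through an open transition state with silyl transfer to O1 (asymmetric Mukaiyama aldol; closest known type: the tin–diamine anti-selective aldol of (Z)-α-benzyloxy silyl ketene acetals with aromatic aldehydes), after which fluoride frees the O1 alkoxide of 9, which displaces fluoride at C8a, and the expelled fluoride desilylates the next molecule of 9, so that Me3SiF is the only by-product (closest known type: fluoride-catalysed SNAr of aryl fluorides by silyl ethers). Ring C closes in a 6-exo addition–elimination through a Meisenheimer complex whose negative charge sits on C4a and is absorbed by the C4 carbonyl. C2 is set by the chiral diamine on tin, which should leave the Si face of the bound aldehyde open to attack and so give 2R, and C3 is set by chelation of its benzyloxy oxygen to tin, which should favour the anti adduct and hence the 2,3-trans ring; a minor syn adduct would carry the same C2 configuration and should converge on the trans product by epimerisation of the enolisable C3 centre, trans-diequatorial being the stable arrangement. The step needs the O1 alkoxide to close onto C8a faster than it undergoes retro-aldol cleavage, which the ortho acyl group, the two meta benzyloxy groups and fluorine as nucleofuge on ring A should secure at low temperature. Chemo- and regioselectivity are fixed by the substrate, since O3 is a benzyl ether, ring A carries one fluorine only and a four-membered closure from C3 or the enolate oxygen is not possible.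

Step 5
Reactants: 10 (2R,3R)-3,5,7-tris(benzyloxy)-2-[3,4,5-tris(benzyloxy)phenyl]chroman-4-one
Product: 12 (2R,3S)-3,5,7-tris(benzyloxy)-2-[3,4,5-tris(benzyloxy)phenyl]chromane, via flavan-4-ol 11 (not isolated)
Conditions: NaBH4, THF/MeOH, 0 °C; solvent exchange; then Et3SiH, CF3CO2H, CH2Cl2, −40 °C
Reagents that add atoms: none
Why: Borohydride reduction of the ketone followed by acid ionisation of the resulting C4 alcohol, which is benzylic to the 2,4,6-trioxygenated ring A, gives a cation that triethylsilane reduces to CH2 (ionic hydrogenation) without touching C2 or C3.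

Step 6
Reactants: 13 4-(benzyloxy)-1-bromo-2-fluorobenzene; 3 2-(benzyloxy)-N-methoxy-N-methylacetamide
Product: 15 2-(benzyloxy)-1-[4-(benzyloxy)-2-fluorophenyl]ethan-1-one, via aryllithium 14 (not isolated)
Conditions: n-BuLi, THF, −78 °C; then 3, −78 to −40 °C; H2O
Reagents that add atoms: none
Why: Bromine–lithium exchange at low temperature is faster than ortho-metalation or LiF loss and fixes the metal ortho to fluorine and para to the benzyloxy group, and acylation by the Weinreb amide then stops at the ketone (Weinreb ketone synthesis).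

Step 7
Reactants: 15 2-(benzyloxy)-1-[4-(benzyloxy)-2-fluorophenyl]ethan-1-one
Product: 17 {[(Z)-2-(benzyloxy)-1-[4-(benzyloxy)-2-fluorophenyl]ethenyl]oxy}trimethylsilane, via lithium enolate 16 (not isolated)
Conditions: LiN(SiMe3)2, THF, −78 °C; Me3SiCl, −78 °C to rt
Reagents that add atoms: chlorotrimethylsilane, C[Si](C)(C)Cl
Why: As in step 3, the chelated lithium enolate is trapped on oxygen to give the (Z)-enol silane (silyl enol ether formation).

Step 8
Reactants: 17 {[(Z)-2-(benzyloxy)-1-[4-(benzyloxy)-2-fluorophenyl]ethenyl]oxy}trimethylsilane; 8 3,4,5-tris(benzyloxy)benzaldehyde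
Product: 19 (2R,3R)-3,7-bis(benzyloxy)-2-[3,4,5-tris(benzyloxy)phenyl]chroman-4-one, via anti-aldol silyl ether 18 (not isolated)
Conditions: Sn(OTf)2 (20 mol%), (S)-1-ethyl-2-(piperidin-1-ylmethyl)pyrrolidine (24 mol%), EtCN, −78 °C, slow addition of 17 and 8; then Bu4N[Ph3SiF2] (0.5 equiv), THF, −78 to −20 °C; AcOH
Reagents that add atoms: none
Why: Proposed new method: as in step 4, the divalent tin–diamine Lewis acid should direct the enol carbon of 17 to the Si face of 8 with chelation-controlled anti selectivity (closest known type: the tin–diamine Mukaiyama aldol of (Z)-α-benzyloxy silyl ketene acetals), and the fluoride-relayed 6-exo SNAr of the O1 alkoxide of 18 at the fluorine-bearing carbon ortho to the ketone (closest known type: fluoride-catalysed SNAr of aryl fluorides by silyl ethers) then closes ring C as the 2R,3R trans-chromanone.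

Step 9
Reactants: 19 (2R,3R)-3,7-bis(benzyloxy)-2-[3,4,5-tris(benzyloxy)phenyl]chroman-4-one
Product: 20 (2R,3S,4R)-3,7-bis(benzyloxy)-2-[3,4,5-tris(benzyloxy)phenyl]chroman-4-ol
Conditions: NaBH4, THF/MeOH, 0 °C
Reagents that add atoms: none
Why: Borohydride should add to the C4 carbonyl along the axial trajectory of the half-chair that keeps the C2 aryl and C3 benzyloxy groups equatorial, giving mainly the all-equatorial 4R alcohol (hydride reduction), and a minor 4S epimer is equally useful because C4 is ionised in step 10.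

Step 10
Reactants: 20 (2R,3S,4R)-3,7-bis(benzyloxy)-2-[3,4,5-tris(benzyloxy)phenyl]chroman-4-ol; 12 (2R,3S)-3,5,7-tris(benzyloxy)-2-[3,4,5-tris(benzyloxy)phenyl]chromane
Product: 21 (2R,3S,4S)-3,7-bis(benzyloxy)-4-[(2R,3S)-3,5,7-tris(benzyloxy)-2-[3,4,5-tris(benzyloxy)phenyl]chroman-8-yl]-2-[3,4,5-tris(benzyloxy)phenyl]chromane
Conditions: BF3·OEt2, 12 (2 equiv), CH2Cl2, −78 to −30 °C
Reagents that add atoms: none
Why: BF3 ionises the C4 alcohol of 20 to a benzylic cation stabilised by O1 and the para 7-benzyloxy group, and ring A of 12, a phloroglucinol triether far more nucleophilic than ring A of 20, should attack through C8 from the face anti to the neighbouring C3 benzyloxy group, which gives the 3,4-trans (4α, 4S) bond (Friedel–Crafts alkylation).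

Step 11
Reactants: 21 (2R,3S,4S)-3,7-bis(benzyloxy)-4-[(2R,3S)-3,5,7-tris(benzyloxy)-2-[3,4,5-tris(benzyloxy)phenyl]chroman-8-yl]-2-[3,4,5-tris(benzyloxy)phenyl]chromane
Product: 22 robinetinidol-(4α,8)-gallocatechin
Conditions: H2 (1 atm), Pd(OH)2/C, THF/MeOH/H2O, rt
Reagents that add atoms: none
Why: Hydrogenolysis over Pd(OH)2/C cleaves all eleven benzyl ethers under neutral conditions that leave the acid-labile interflavan bond, the ring C ethers and every stereocentre untouched (catalytic hydrogenolysis).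

**Compound list**

1 | 1,3,5-trifluorobenzene | Fc1cc(F)cc(F)c1 | starting material
2 | 1,3-bis(benzyloxy)-5-fluorobenzene | Fc1cc(OCc2ccccc2)cc(OCc2ccccc2)c1 | intermediate
3 | 2-(benzyloxy)-N-methoxy-N-methylacetamide | CON(C)C(=O)COCc1ccccc1 | starting material
4 | [2,4-bis(benzyloxy)-6-fluorophenyl]lithium | [Li]c1c(F)cc(OCc2ccccc2)cc1OCc1ccccc1 | intermediate
5 | 2-(benzyloxy)-1-[2,4-bis(benzyloxy)-6-fluorophenyl]ethan-1-one | O=C(COCc1ccccc1)c1c(F)cc(OCc2ccccc2)cc1OCc1ccccc1 | intermediate
6 | lithium (Z)-2-(benzyloxy)-1-[2,4-bis(benzyloxy)-6-fluorophenyl]ethen-1-olate | [Li]O/C(=C\OCc1ccccc1)c1c(F)cc(OCc2ccccc2)cc1OCc1ccccc1 | intermediate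
7 | {[(Z)-2-(benzyloxy)-1-[2,4-bis(benzyloxy)-6-fluorophenyl]ethenyl]oxy}trimethylsilane | C[Si](C)(C)O/C(=C\OCc1ccccc1)c1c(F)cc(OCc2ccccc2)cc1OCc1ccccc1 | intermediate
8 | 3,4,5-tris(benzyloxy)benzaldehyde | O=Cc1cc(OCc2ccccc2)c(OCc2ccccc2)c(OCc2ccccc2)c1 | starting material
9 | (2R,3R)-2-(benzyloxy)-1-[2,4-bis(benzyloxy)-6-fluorophenyl]-3-[3,4,5-tris(benzyloxy)phenyl]-3-[(trimethylsilyl)oxy]propan-1-one | C[Si](C)(C)O[C@H](c1cc(OCc2ccccc2)c(OCc2ccccc2)c(OCc2ccccc2)c1)[C@@H](OCc1ccccc1)C(=O)c1c(F)cc(OCc2ccccc2)cc1OCc1ccccc1 | intermediate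
10 | (2R,3R)-3,5,7-tris(benzyloxy)-2-[3,4,5-tris(benzyloxy)phenyl]chroman-4-one | O(Cc1ccccc1)c1cc(OCc2ccccc2)c2c(c1)O[C@H](c1cc(OCc3ccccc3)c(OCc3ccccc3)c(OCc3ccccc3)c1)[C@@H](OCc1ccccc1)C2=O | intermediate
11 | (2R,3S)-3,5,7-tris(benzyloxy)-2-[3,4,5-tris(benzyloxy)phenyl]chroman-4-ol, C4 epimers carried together | O(Cc1ccccc1)c1cc(OCc2ccccc2)c2c(c1)O[C@H](c1cc(OCc3ccccc3)c(OCc3ccccc3)c(OCc3ccccc3)c1)[C@@H](OCc1ccccc1)C2O | intermediate
12 | (2R,3S)-3,5,7-tris(benzyloxy)-2-[3,4,5-tris(benzyloxy)phenyl]chromane (hexa-O-benzylgallocatechin) | O(Cc1ccccc1)c1cc(OCc2ccccc2)c2c(c1)O[C@H](c1cc(OCc3ccccc3)c(OCc3ccccc3)c(OCc3ccccc3)c1)[C@@H](OCc1ccccc1)C2 | intermediate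
13 | 4-(benzyloxy)-1-bromo-2-fluorobenzene | Brc1ccc(OCc2ccccc2)cc1F | starting material
14 | [4-(benzyloxy)-2-fluorophenyl]lithium | [Li]c1ccc(OCc2ccccc2)cc1F | intermediate
15 | 2-(benzyloxy)-1-[4-(benzyloxy)-2-fluorophenyl]ethan-1-one | O=C(COCc1ccccc1)c1ccc(OCc2ccccc2)cc1F | intermediate
16 | lithium (Z)-2-(benzyloxy)-1-[4-(benzyloxy)-2-fluorophenyl]ethen-1-olate | [Li]O/C(=C\OCc1ccccc1)c1ccc(OCc2ccccc2)cc1F | intermediate
17 | {[(Z)-2-(benzyloxy)-1-[4-(benzyloxy)-2-fluorophenyl]ethenyl]oxy}trimethylsilane | C[Si](C)(C)O/C(=C\OCc1ccccc1)c1ccc(OCc2ccccc2)cc1F | intermediate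
18 | (2R,3R)-2-(benzyloxy)-1-[4-(benzyloxy)-2-fluorophenyl]-3-[3,4,5-tris(benzyloxy)phenyl]-3-[(trimethylsilyl)oxy]propan-1-one | C[Si](C)(C)O[C@H](c1cc(OCc2ccccc2)c(OCc2ccccc2)c(OCc2ccccc2)c1)[C@@H](OCc1ccccc1)C(=O)c1ccc(OCc2ccccc2)cc1F | intermediate
19 | (2R,3R)-3,7-bis(benzyloxy)-2-[3,4,5-tris(benzyloxy)phenyl]chroman-4-one | O(Cc1ccccc1)c1ccc2c(c1)O[C@H](c1cc(OCc3ccccc3)c(OCc3ccccc3)c(OCc3ccccc3)c1)[C@@H](OCc1ccccc1)C2=O | intermediate
20 | (2R,3S,4R)-3,7-bis(benzyloxy)-2-[3,4,5-tris(benzyloxy)phenyl]chroman-4-ol | O(Cc1ccccc1)c1ccc2c(c1)O[C@H](c1cc(OCc3ccccc3)c(OCc3ccccc3)c(OCc3ccccc3)c1)[C@@H](OCc1ccccc1)[C@@H]2O | intermediate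
21 | (2R,3S,4S)-3,7-bis(benzyloxy)-4-[(2R,3S)-3,5,7-tris(benzyloxy)-2-[3,4,5-tris(benzyloxy)phenyl]chroman-8-yl]-2-[3,4,5-tris(benzyloxy)phenyl]chromane (undeca-O-benzyl dimer) | O(Cc1ccccc1)c1ccc2c(c1)O[C@H](c1cc(OCc3ccccc3)c(OCc3ccccc3)c(OCc3ccccc3)c1)[C@@H](OCc1ccccc1)[C@@H]2c1c(OCc3ccccc3)cc(OCc3ccccc3)c2c1O[C@H](c1cc(OCc3ccccc3)c(OCc3ccccc3)c(OCc3ccccc3)c1)[C@@H](OCc1ccccc1)C2 | intermediate
22 | robinetinidol-(4α,8)-gallocatechin | Oc1ccc2c(c1)O[C@H](c1cc(O)c(O)c(O)c1)[C@@H](O)[C@@H]2c1c(O)cc(O)c2c1O[C@H](c1cc(O)c(O)c(O)c1)[C@@H](O)C2 | target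

**Summary**

Total step count: 11.
Longest linear sequence: 7 steps (steps 1, 2, 3, 4, 5, 10 and 11).

**Steps most likely to fail**

1. Step 4. In the fluoride stage the O1 alkoxide may undergo retro-aldol cleavage, or the product may enolise at C3 and open at O1–C2, before or after ring closure, which would erode the configuration at C2 and C3. The fallback uses known chemistry and postpones ring closure until no carbonyl is left. It sets out from 7 and 8: the tin–diamine aldol is stopped before any fluoride is added, and acidic aqueous work-up hydrolyses silyl ether 9 to the β-hydroxy ketone (2R,3R)-2-(benzyloxy)-1-[2,4-bis(benzyloxy)-6-fluorophenyl]-3-hydroxy-3-[3,4,5-tris(benzyloxy)phenyl]propan-1-one F1. Reduction with NaBH4 in THF/MeOH gives the 1,3-diol (1R,2R)-2-(benzyloxy)-3-[2,4-bis(benzyloxy)-6-fluorophenyl]-1-[3,4,5-tris(benzyloxy)phenyl]propane-1,3-diol F2 (C3 epimers), which can no longer fragment. NaH in NMP at about 90 °C should then close ring C by alkoxide SNAr on the non-activated fluoroarene, since only the alkoxide at the carbon bearing ring B can reach the C–F carbon through a six-membered transition state. This gives flavan-4-ol 11, where the route is rejoined; the Et3SiH/CF3CO2H stage of step 5 then leads to 12.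

2. Step 8. Facial control by the tin–diamine catalyst may be insufficient on the less hindered enol silane 17, or a background silyl-triflate-catalysed aldol may intervene, lowering the enantiomeric purity. The fallback uses known chemistry and moves stereocontrol to a kinetic resolution. It sets out from 15 and 8: the lithium enolate of 15 (LiN(SiMe3)2, THF, −78 °C) adds to 8 to give racemic 2-(benzyloxy)-1-[4-(benzyloxy)-2-fluorophenyl]-3-hydroxy-3-[3,4,5-tris(benzyloxy)phenyl]propan-1-one F3 as a diastereomer mixture. K2CO3 in DMF closes ring C by SNAr and equilibrates C3 to the trans isomer, giving the racemate made up of 19 and its enantiomer (2S,3S)-3,7-bis(benzyloxy)-2-[3,4,5-tris(benzyloxy)phenyl]chroman-4-one F4. Asymmetric transfer hydrogenation with RuCl(p-cymene)[(S,S)-TsDPEN] in HCO2H/Et3N, stopped near half conversion, should reduce the 2R,3R enantiomer faster and deliver 20 directly, where the route is rejoined; unreacted F4 is separated.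

3. Step 10. Alkylation may compete at C6 of the gallocatechin ring A or from the face syn to the C3 benzyloxy group, the product may be alkylated a second time, or the cation may eliminate to a flav-3-ene. The fallback condenses the free phenols in water and sets out from 12 and 19. Hydrogenolysis of 12 (H2, Pd(OH)2/C) gives (+)-gallocatechin F5, and hydrogenolysis of 19 (H2, Pd/C, EtOAc/MeOH) gives (+)-dihydrorobinetin F6. NaBH4 in EtOH reduces F6 to the flavan-3,4-diol leucorobinetinidin F7. F7 and an excess of F5 in 0.1 M aqueous HCl at rt should condense by the classical acid-catalysed flavan-3,4-diol/flavan-3-ol reaction, in which the 5-deoxy cation attacks only the phloroglucinol ring, mainly at C8 and with 3,4-trans geometry. This gives 22 directly after chromatography on Sephadex LH-20, where the route is rejoined.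

**Further compounds**

F1 | step 4 | (2R,3R)-2-(benzyloxy)-1-[2,4-bis(benzyloxy)-6-fluorophenyl]-3-hydroxy-3-[3,4,5-tris(benzyloxy)phenyl]propan-1-one | O[C@H](c1cc(OCc2ccccc2)c(OCc2ccccc2)c(OCc2ccccc2)c1)[C@@H](OCc1ccccc1)C(=O)c1c(F)cc(OCc2ccccc2)cc1OCc1ccccc1
F2 | step 4 | (1R,2R)-2-(benzyloxy)-3-[2,4-bis(benzyloxy)-6-fluorophenyl]-1-[3,4,5-tris(benzyloxy)phenyl]propane-1,3-diol, C3 epimers | O[C@H](c1cc(OCc2ccccc2)c(OCc2ccccc2)c(OCc2ccccc2)c1)[C@@H](OCc1ccccc1)C(O)c1c(F)cc(OCc2ccccc2)cc1OCc1ccccc1
F3 | step 8 | 2-(benzyloxy)-1-[4-(benzyloxy)-2-fluorophenyl]-3-hydroxy-3-[3,4,5-tris(benzyloxy)phenyl]propan-1-one, racemic diastereomer mixture | OC(c1cc(OCc2ccccc2)c(OCc2ccccc2)c(OCc2ccccc2)c1)C(OCc1ccccc1)C(=O)c1ccc(OCc2ccccc2)cc1F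
F4 | step 8 | (2S,3S)-3,7-bis(benzyloxy)-2-[3,4,5-tris(benzyloxy)phenyl]chroman-4-one | O(Cc1ccccc1)c1ccc2c(c1)O[C@@H](c1cc(OCc3ccccc3)c(OCc3ccccc3)c(OCc3ccccc3)c1)[C@H](OCc1ccccc1)C2=O
F5 | step 10 | (+)-gallocatechin, (2R,3S)-2-(3,4,5-trihydroxyphenyl)chromane-3,5,7-triol | Oc1cc(O)c2c(c1)O[C@H](c1cc(O)c(O)c(O)c1)[C@@H](O)C2
F6 | step 10 | (+)-dihydrorobinetin, (2R,3R)-3,7-dihydroxy-2-(3,4,5-trihydroxyphenyl)chroman-4-one | Oc1ccc2c(c1)O[C@H](c1cc(O)c(O)c(O)c1)[C@@H](O)C2=O
F7 | step 10 | leucorobinetinidin, (2R,3S,4R)-2-(3,4,5-trihydroxyphenyl)chromane-3,4,7-triol | Oc1ccc2c(c1)O[C@H](c1cc(O)c(O)c(O)c1)[C@@H](O)[C@@H]2O
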